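The route rests on closing the dihydropyran ring of ring A at carbon instead of at oxygen. A tertiary propargyl ether is first placed on the oxygen that becomes O5. Cationic monovalent gold then makes C6 attack the terminal alkyne carbon in a 6-endo-dig hydroarylation. C6 is the only free ring carbon ortho to O5, flanked by O5 and O7 and para to the future O1, so the bond from C6 to the pyran CH carbon forms with full regiocontrol; hydrogenation turns that =CH into the CH2. The chroman ketone is then converted into a 3-iodochromone, coupled with a ring B chromene boronate, cyclised oxidatively to the coumaronochromone, and prenylated at C8 by O-allylation and Claisen rearrangement.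

Key step: step 3

Remark on locants: chromone and isoflavone locants are used throughout (O1, C2, C3, C4, ring A C4a–C8a, ring B C1'–C6'); in the coumaronochromones the furan oxygen links C2 and C2'. The target has no stereocentre; only enaminone 6 has a defined (E) double bond.

Assumption: tert-butyl (2-methylbut-3-en-2-yl) carbonate is taken as a catalogue reagent.

Step 1
Reactants: 1 2,4,6-trihydroxyacetophenone
Product: 2 1-[2,6-dihydroxy-4-(methoxymethoxy)phenyl]ethan-1-one
Conditions: MOMCl (1.0 equiv), iPr2NEt, THF/CH2Cl2, 0 °C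
Reagents that add atoms: chloromethyl methyl ether, COCCl
Why: O-alkylation of a phenol with an α-chloro ether (MOM protection); the 4-hydroxyl is the most acidic one and the only one not hydrogen-bonded to the acetyl group, so one equivalent of reagent should give mainly the 4-ether.

Step 2
Reactants: 2 1-[2,6-dihydroxy-4-(methoxymethoxy)phenyl]ethan-1-one
Product: 3 1-[2-hydroxy-4-(methoxymethoxy)-6-[(2-methylbut-3-yn-2-yl)oxy]phenyl]ethan-1-one
Conditions: 3-chloro-3-methylbut-1-yne (1.2 equiv), DBU, CuCl2·2H2O (1 mol %), MeCN, 0 °C to rt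
Reagents that add atoms: 3-chloro-3-methylbut-1-yne, CC(C)(Cl)C#C
Why: Copper-catalysed propargylic etherification of a phenol with a tertiary propargyl chloride; the two ortho hydroxyls are equivalent, and after the first alkylation the remaining one is held in a hydrogen bond to the ketone, which should stop the reaction at the mono-ether.

Step 3
Reactants: 3 1-[2-hydroxy-4-(methoxymethoxy)-6-[(2-methylbut-3-yn-2-yl)oxy]phenyl]ethan-1-one
Product: 4 1-[7-hydroxy-5-(methoxymethoxy)-2,2-dimethyl-2H-chromen-8-yl]ethan-1-one
Conditions: Ph3PAuNTf2 (5 mol %), CH2Cl2, rt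
Reagents that add atoms: none
Why: The cationic monovalent gold complex binds the terminal alkyne, the ring carbon between the propargyloxy and MOM-oxy carbons (para to the free hydroxyl, the future C6) attacks the terminal alkyne carbon in Friedel–Crafts fashion, and rearomatisation followed by protodeauration of the vinylgold species releases the 2H-chromene and the catalyst. The closest known reaction type is the gold- or platinum-catalysed intramolecular hydroarylation (cycloisomerisation) of aryl propargyl ethers to 2H-chromenes. The pyran ring is closed in the 6-endo-dig mode at the aryl–carbon bond, while the O–C(CH3)2 bond made in step 2 stays intact. No stereocentre is formed. The step needs endo over 5-exo-dig closure and attack at a single ring carbon: the short O–C(CH3)2 tether cannot bring the internal alkyne carbon to the ring without a strained exocyclic vinyl cation, the other ortho position carries the acetyl group, and the attacked carbon is the most electron-rich site of the ring, flanked by two oxygens, with the gem-dimethyl group favouring the reactive conformer. Room temperature keeps the thermal propargyl Claisen pathway, which would close the ring at oxygen, out of play.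

Step 4
Reactants: 4 1-[7-hydroxy-5-(methoxymethoxy)-2,2-dimethyl-2H-chromen-8-yl]ethan-1-one
Product: 5 1-[7-hydroxy-5-(methoxymethoxy)-2,2-dimethyl-3,4-dihydro-2H-chromen-8-yl]ethan-1-one
Conditions: H2 (1 atm), 10% Pd/C, EtOAc, rt
Reagents that add atoms: none
Why: Heterogeneous catalytic hydrogenation of the styrene-type C3=C4 bond converts the chromene into the chroman and so turns the ring-bound =CH into the benzylic CH2; the chelated aryl ketone and the MOM ether should be inert at 1 atm.

Step 5
Reactants: 5 1-[7-hydroxy-5-(methoxymethoxy)-2,2-dimethyl-3,4-dihydro-2H-chromen-8-yl]ethan-1-one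
Product: 7 3-iodo-7-(methoxymethoxy)chromen-4-one bearing the 2,2-dimethyldihydropyran ring (O on C5; CH2 on C6), via enaminone 6 (not isolated)
Conditions: Me2NCH(OMe)2, PhMe, 95 °C; evaporate; then I2, CHCl3, rt
Reagents that add atoms: N,N-dimethylformamide dimethyl acetal, COC(OC)N(C)C; iodine, II
Why: Enaminone formation from the methyl ketone followed by iodine-induced cyclisation (α-iodination, attack of the ortho phenol on the iminium carbon, loss of dimethylamine) is the standard 3-iodochromone synthesis, and because the phenol used is the one beside the acetyl group, the dihydropyran oxygen ends up on C5 with its CH2 on C6.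

Step 6
Reactants: 8 5-bromo-2,4-dihydroxybenzaldehyde
Product: 9 2-bromo-4-formyl-5-hydroxyphenyl 2,2-dimethylpropanoate
Conditions: PivCl (1.05 equiv), Et3N, CH2Cl2, 0 °C
Reagents that add atoms: pivaloyl chloride, CC(C)(C)C(Cl)=O
Why: Selective O-acylation: the 2-hydroxyl is deactivated by its hydrogen bond to the aldehyde, so the acyl chloride should take the 4-hydroxyl, the later 2'-oxygen.

Step 7
Reactants: 9 2-bromo-4-formyl-5-hydroxyphenyl 2,2-dimethylpropanoate
Product: 10 2-bromo-4-formyl-5-[(2-methylbut-3-yn-2-yl)oxy]phenyl 2,2-dimethylpropanoate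
Conditions: 3-chloro-3-methylbut-1-yne (1.3 equiv), DBU, CuCl2·2H2O (1 mol %), MeCN, 0 °C to rt
Reagents that add atoms: 3-chloro-3-methylbut-1-yne, CC(C)(Cl)C#C
Why: The same copper-catalysed propargylic etherification as in step 2 alkylates the only free phenol, the later chromene oxygen O4', and the hindered pivalate should resist acyl transfer under the amidine base.

Step 8
Reactants: 10 2-bromo-4-formyl-5-[(2-methylbut-3-yn-2-yl)oxy]phenyl 2,2-dimethylpropanoate
Product: 12 2-bromo-4-hydroxy-5-[(2-methylbut-3-yn-2-yl)oxy]phenyl 2,2-dimethylpropanoate, via aryl formate 11 (not isolated)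
Conditions: mCPBA, CH2Cl2, 0 °C to rt; aq. NaHCO3 wash; then Et3N (cat.), MeOH, 0 °C
Reagents that add atoms: meta-chloroperoxybenzoic acid, OOC(=O)c1cccc(Cl)c1
Why: Baeyer–Villiger (Dakin-type) oxidation of an ortho-alkoxybenzaldehyde with aryl migration gives the aryl formate, which is methanolysed far faster than the hindered pivalate; the terminal alkyne is inert to the peracid, which is why the oxidation is placed before the chromene double bond exists.

Step 9
Reactants: 12 2-bromo-4-hydroxy-5-[(2-methylbut-3-yn-2-yl)oxy]phenyl 2,2-dimethylpropanoate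
Product: 13 2-bromo-4-(methoxymethoxy)-5-[(2-methylbut-3-yn-2-yl)oxy]phenyl 2,2-dimethylpropanoate
Conditions: MOMCl, iPr2NEt, CH2Cl2, 0 °C to rt
Reagents that add atoms: chloromethyl methyl ether, COCCl
Why: MOM protection (O-alkylation) of the only free phenol masks the later 5'-hydroxyl, so that ring B is not a free hydroquinone in the oxidative step 13.

Step 10
Reactants: 13 2-bromo-4-(methoxymethoxy)-5-[(2-methylbut-3-yn-2-yl)oxy]phenyl 2,2-dimethylpropanoate
Product: 14 6-bromo-8-(methoxymethoxy)-2,2-dimethyl-2H-chromen-5-yl 2,2-dimethylpropanoate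
Conditions: xylenes, 140 °C
Reagents that add atoms: none
Why: Thermal aromatic propargyl Claisen rearrangement followed by 1,5-hydrogen shift and oxa-6π electrocyclisation is the classical chromene synthesis from aryl 1,1-dimethylpropargyl ethers, and the only free position ortho to the ether oxygen is the carbon between the two oxygenated carbons, so a single chromene should form.

Step 11
Reactants: 14 6-bromo-8-(methoxymethoxy)-2,2-dimethyl-2H-chromen-5-yl 2,2-dimethylpropanoate
Product: 15 8-(methoxymethoxy)-2,2-dimethyl-6-(4,4,5,5-tetramethyl-1,3,2-dioxaborolan-2-yl)-2H-chromen-5-yl 2,2-dimethylpropanoate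
Conditions: B2pin2, Pd(dppf)Cl2 (5 mol %), KOAc, 1,4-dioxane, 90 °C
Reagents that add atoms: bis(pinacolato)diboron, CC1(C)OB(OC1(C)C)B1OC(C)(C)C(C)(C)O1
Why: Miyaura borylation of the aryl bromide under acetate conditions, which should tolerate the pivalate, the MOM ether and the chromene double bond.

Step 12
Reactants: 7 dihydropyrano-fused 3-iodochromone; 15 chromene pinacol boronate
Product: 17 2'-hydroxyisoflavone (7 in which iodine is replaced by 5-hydroxy-8-(methoxymethoxy)-2,2-dimethyl-2H-chromen-6-yl), via isoflavone pivalate 16 (not isolated)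
Conditions: Pd(dppf)Cl2 (5 mol %), K2CO3, 1,4-dioxane/H2O, 80 °C; then MeOH, 50 °C
Reagents that add atoms: none
Why: Suzuki–Miyaura coupling of a 3-iodochromone with an arylboronate is the established isoflavone construction, and carbonate-mediated methanolysis (transesterification) of the aryl pivalate in the same flask frees the 2'-hydroxyl needed for the next step.

Step 13
Reactants: 17 2'-hydroxyisoflavone
Product: 18 7,5'-bis(methoxymethoxy) coumaronochromone (17 with the 2'-oxygen bonded to C2)
Conditions: DDQ (1.2 equiv), 1,4-dioxane, rt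
Reagents that add atoms: none
Why: DDQ-mediated dehydrogenative cyclisation of a 2'-hydroxyisoflavone (oxa-Michael addition of the 2'-hydroxyl to C2 and removal of two hydrogens by the quinone) is the known entry to coumaronochromones; the two other phenols are masked and the reaction is run at room temperature so that the ring A chroman CH2 should not be dehydrogenated.

Step 14
Reactants: 18 7,5'-bis(methoxymethoxy) coumaronochromone
Product: 19 7,5'-dihydroxy coumaronochromone (the target without its prenyl group)
Conditions: HCl (3 M in MeOH), THF, 40 °C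
Reagents that add atoms: none
Why: Acid-catalysed acetal cleavage (transacetalisation to dimethoxymethane) removes both MOM groups; the chroman, the chromene and the benzofuran-fused chromone should tolerate dilute methanolic HCl.

Step 15
Reactants: 19 7,5'-dihydroxy coumaronochromone
Product: 20 7-O-(2-methylbut-3-en-2-yl) ether of 19
Conditions: tert-butyl (2-methylbut-3-en-2-yl) carbonate (1.1 equiv), Pd(PPh3)4 (3 mol %), THF, 0 °C
Reagents that add atoms: tert-butyl (2-methylbut-3-en-2-yl) carbonate, C=CC(C)(C)OC(=O)OC(C)(C)C
Why: Decarboxylative Tsuji–Trost O-allylation: the tert-butoxide released with CO2 should deprotonate only the far more acidic 7-hydroxyl (para to the chromone carbonyl, a vinylogous acid), whose phenoxide attacks the π-prenyl palladium cation at the substituted terminus to give the tertiary allyl ether under kinetic control at 0 °C.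

Step 16
Reactants: 20 7-O-(2-methylbut-3-en-2-yl) ether
Product: 21 CNP0081330.0 (8-prenyl-7,5'-dihydroxy coumaronochromone with the ring A dihydropyran and the ring B chromene)
Conditions: Eu(fod)3 (10 mol %), CHCl3, 60 °C
Reagents that add atoms: none
Why: Aromatic Claisen rearrangement ([3,3]) of the 1,1-dimethylallyl aryl ether, accelerated by the europium Lewis acid, delivers the prenyl group to C8, the only ortho position that can rearomatise because C6 is quaternary, and regenerates the 7-hydroxyl.

Compound list

1 | 2,4,6-trihydroxyacetophenone | CC(=O)c1c(O)cc(O)cc1O | starting material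
2 | 1-[2,6-dihydroxy-4-(methoxymethoxy)phenyl]ethan-1-one | CC(=O)c1c(O)cc(OCOC)cc1O | intermediate
3 | 1-[2-hydroxy-4-(methoxymethoxy)-6-[(2-methylbut-3-yn-2-yl)oxy]phenyl]ethan-1-one | CC(=O)c1c(O)cc(OCOC)cc1OC(C)(C)C#C | intermediate
4 | 1-[7-hydroxy-5-(methoxymethoxy)-2,2-dimethyl-2H-chromen-8-yl]ethan-1-one | CC(=O)c1c(O)cc(OCOC)c2c1OC(C)(C)C=C2 | intermediate
5 | 1-[7-hydroxy-5-(methoxymethoxy)-2,2-dimethyl-3,4-dihydro-2H-chromen-8-yl]ethan-1-one | CC(=O)c1c(O)cc(OCOC)c2c1OC(C)(C)CC2 | intermediate
6 | (E)-3-(dimethylamino)-1-[7-hydroxy-5-(methoxymethoxy)-2,2-dimethyl-3,4-dihydro-2H-chromen-8-yl]prop-2-en-1-one | CN(C)/C=C/C(=O)c1c(O)cc(OCOC)c2c1OC(C)(C)CC2 | intermediate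
7 | 3-iodo-7-(methoxymethoxy)chromen-4-one with a 2,2-dimethyl-3,4-dihydro-2H-pyran ring fused at C5 (ring O) and C6 (CH2) | O=c1c(I)coc2cc(OCOC)c3c(c12)OC(C)(C)CC3 | intermediate
8 | 5-bromo-2,4-dihydroxybenzaldehyde | O=Cc1cc(Br)c(O)cc1O | starting material
9 | 2-bromo-4-formyl-5-hydroxyphenyl 2,2-dimethylpropanoate | O=Cc1cc(Br)c(OC(=O)C(C)(C)C)cc1O | intermediate
10 | 2-bromo-4-formyl-5-[(2-methylbut-3-yn-2-yl)oxy]phenyl 2,2-dimethylpropanoate | O=Cc1cc(Br)c(OC(=O)C(C)(C)C)cc1OC(C)(C)C#C | intermediate
11 | 2-bromo-4-(formyloxy)-5-[(2-methylbut-3-yn-2-yl)oxy]phenyl 2,2-dimethylpropanoate | O=COc1cc(Br)c(OC(=O)C(C)(C)C)cc1OC(C)(C)C#C | intermediate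
12 | 2-bromo-4-hydroxy-5-[(2-methylbut-3-yn-2-yl)oxy]phenyl 2,2-dimethylpropanoate | Oc1cc(Br)c(OC(=O)C(C)(C)C)cc1OC(C)(C)C#C | intermediate
13 | 2-bromo-4-(methoxymethoxy)-5-[(2-methylbut-3-yn-2-yl)oxy]phenyl 2,2-dimethylpropanoate | COCOc1cc(Br)c(OC(=O)C(C)(C)C)cc1OC(C)(C)C#C | intermediate
14 | 6-bromo-8-(methoxymethoxy)-2,2-dimethyl-2H-chromen-5-yl 2,2-dimethylpropanoate | COCOc1cc(Br)c(OC(=O)C(C)(C)C)c2c1OC(C)(C)C=C2 | intermediate
15 | 8-(methoxymethoxy)-2,2-dimethyl-6-(4,4,5,5-tetramethyl-1,3,2-dioxaborolan-2-yl)-2H-chromen-5-yl 2,2-dimethylpropanoate | COCOc1cc(B3OC(C)(C)C(C)(C)O3)c(OC(=O)C(C)(C)C)c2c1OC(C)(C)C=C2 | intermediate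
16 | isoflavone pivalate: 7 in which iodine is replaced by the 8-(methoxymethoxy)-2,2-dimethyl-5-(pivaloyloxy)-2H-chromen-6-yl group | O=c1c(-c2cc(OCOC)c3c(c2OC(=O)C(C)(C)C)C=CC(C)(C)O3)coc2cc(OCOC)c3c(c12)OC(C)(C)CC3 | intermediate
17 | 2'-hydroxyisoflavone: 7 in which iodine is replaced by the 5-hydroxy-8-(methoxymethoxy)-2,2-dimethyl-2H-chromen-6-yl group | O=c1c(-c2cc(OCOC)c3c(c2O)C=CC(C)(C)O3)coc2cc(OCOC)c3c(c12)OC(C)(C)CC3 | intermediate
18 | 7,5'-bis(methoxymethoxy) coumaronochromone: furan oxygen from C2 to C2', 2,2-dimethyldihydropyran on ring A (O at C5, CH2 at C6), 2,2-dimethylchromene on ring B (CH= at C3', O at C4') | c1c(OCOC)c2c(c3c(=O)c4c(oc13)oc1c3c(c(OCOC)cc14)OC(C)(C)C=C3)OC(C)(C)CC2 | intermediate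
19 | 7,5'-dihydroxy coumaronochromone (18 without the two MOM groups) | c1c(O)c2c(c3c(=O)c4c(oc13)oc1c3c(c(O)cc14)OC(C)(C)C=C3)OC(C)(C)CC2 | intermediate
20 | 7-O-(2-methylbut-3-en-2-yl) ether of 19 | c1c(OC(C)(C)C=C)c2c(c3c(=O)c4c(oc13)oc1c3c(c(O)cc14)OC(C)(C)C=C3)OC(C)(C)CC2 | intermediate
21 | CNP0081330.0: 19 carrying a 3-methylbut-2-enyl group at C8 | CC(C)=CCc1c(O)c2c(c3c(=O)c4c(oc13)oc1c3c(c(O)cc14)OC(C)(C)C=C3)OC(C)(C)CC2 | target

Total step count: 16. Longest linear sequence: 11 steps (steps 6–11 from 8, then steps 12–16).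

Steps most likely to fail

Step 13. The process at risk is over-oxidation: DDQ may abstract hydride from the benzylic CH2 of the ring A chroman (the cation is stabilised by O5, O7 and O1) and dehydrogenate it to a chromene. It may also oxidise the para-alkoxyphenol of ring B towards a quinone instead of closing the furan. The fallback avoids any oxidant by closing the furan through addition–elimination at a C2 that already carries a leaving group; it sets out from 5 and comes back at 18. Ketone 5 is condensed with CS2 (t-BuOK, THF, 0 °C to rt) to the ring A 4-hydroxy-2H-chromene-2-thione F1. This is S-methylated (MeI, K2CO3, acetone) to the 2-(methylsulfanyl)chromone F2 and iodinated at C3 (N-iodosuccinimide, MeCN) to the 3-iodo-2-(methylsulfanyl)chromone F3. Suzuki–Miyaura coupling of F3 with 15 under the conditions of step 12 should give the 2-(methylsulfanyl)isoflavone pivalate F4 and, after methanolysis, the 2'-hydroxy-2-(methylsulfanyl)isoflavone F5. Its phenoxide (K2CO3, DMF, 80 °C) adds to C2 and expels methanethiolate to give 18.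

Step 15. The process at risk is reversible ionisation of the tertiary allyl aryl ether by zerovalent palladium, because the 7-oxychromone is a good leaving group. This lets the branched ether drift to the linear O-prenyl ether and lets the 5'-hydroxyl compete for the allyl cation, so O-selectivity and regioselectivity are lost. The fallback makes the ether irreversibly at the alkyne oxidation level; it sets out from 19 and comes back at 20. Diol 19 is treated with 3-chloro-3-methylbut-1-yne (1.0 equiv), DBU (1.0 equiv) and CuCl2·2H2O (cat.) in MeCN at 0 °C, where only the 7-phenoxide is present and the product cannot re-ionise. This should give the 7-O-(2-methylbut-3-yn-2-yl) ether F6. Semi-hydrogenation (H2, Pd/CaCO3 poisoned with Pb(OAc)2, quinoline, EtOAc) then leads to 20.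

Step 3. The process at risk is ionisation of the tertiary propargylic C–O bond by the Lewis-acidic gold cation, with loss of the C5 unit and return to 2, in competition with ring attack; the chelating hydroxy ketone may also sequester the catalyst. The fallback closes the same ring bond at the sp3 level by intramolecular C-alkylation; it sets out from 3 and comes back at 5. Alkyne 3 is semi-hydrogenated (H2, Pd/CaCO3 poisoned with Pb(OAc)2, quinoline, EtOAc) to the 1,1-dimethylallyl ether F7. This is hydroborated and oxidised (9-BBN, THF; then NaBO3·4H2O) to the primary alcohol F8 and converted (I2, PPh3, imidazole, CH2Cl2) into the primary iodide F9. With K2CO3 in DMF at 60 °C the phenoxide should alkylate through its para carbon (6-exo-tet, the same ring carbon as in step 3) and tautomerise to chroman 5, so that step 4 is no longer needed.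

Further compounds

F1 | step 13 | 4-hydroxy-5-(methoxymethoxy)-substituted 2H-chromene-2-thione with the 2,2-dimethyldihydropyran ring (O on C5, CH2 on C6; chromone locants, MOM-oxy on C7) | S=c1cc(O)c2c3OC(C)(C)CCc3c(OCOC)cc2o1
F2 | step 13 | 7-(methoxymethoxy)-2-(methylsulfanyl)chromen-4-one with the 2,2-dimethyldihydropyran ring (O on C5, CH2 on C6) | CSc1cc(=O)c2c3OC(C)(C)CCc3c(OCOC)cc2o1
F3 | step 13 | 3-iodo-7-(methoxymethoxy)-2-(methylsulfanyl)chromen-4-one with the 2,2-dimethyldihydropyran ring (O on C5, CH2 on C6) | CSc1oc2cc(OCOC)c3CCC(C)(C)Oc3c2c(=O)c1I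
F4 | step 13 | 2-(methylsulfanyl)isoflavone pivalate: F3 in which iodine is replaced by the 8-(methoxymethoxy)-2,2-dimethyl-5-(pivaloyloxy)-2H-chromen-6-yl group | CSc1oc2cc(OCOC)c3CCC(C)(C)Oc3c2c(=O)c1-c1cc(OCOC)c2OC(C)(C)C=Cc2c1OC(=O)C(C)(C)C
F5 | step 13 | 2'-hydroxy-2-(methylsulfanyl)isoflavone: F4 without the pivaloyl group | CSc1oc2cc(OCOC)c3CCC(C)(C)Oc3c2c(=O)c1-c1cc(OCOC)c2OC(C)(C)C=Cc2c1O
F6 | step 15 | 7-O-(2-methylbut-3-yn-2-yl) ether of 19 | c1c(OC(C)(C)C#C)c2c(c3c(=O)c4c(oc13)oc1c3c(c(O)cc14)OC(C)(C)C=C3)OC(C)(C)CC2
F7 | step 3 | 1-[2-hydroxy-4-(methoxymethoxy)-6-[(2-methylbut-3-en-2-yl)oxy]phenyl]ethan-1-one | CC(=O)c1c(O)cc(OCOC)cc1OC(C)(C)C=C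
F8 | step 3 | 1-[2-hydroxy-6-[(4-hydroxy-2-methylbutan-2-yl)oxy]-4-(methoxymethoxy)phenyl]ethan-1-one | CC(=O)c1c(O)cc(OCOC)cc1OC(C)(C)CCO
F9 | step 3 | 1-[2-hydroxy-6-[(4-iodo-2-methylbutan-2-yl)oxy]-4-(methoxymethoxy)phenyl]ethan-1-one | CC(=O)c1c(O)cc(OCOC)cc1OC(C)(C)CCI
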